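Per cent of charge is the wrong unit for comparing these flasks, so I turn the flat readings into molar amount reacted.

| flask | left-handed substrate | right-handed substrate | partner | free catalyst | remark | time |
|---|---|---|---|---|---|---|
| winter | 0.10 M | 0.10 M | 0.20 M | 2.1 mM | run made earlier |  |
| midnight | 0.10 M | 0.10 M | 0.20 M | 4.7 mM | run made earlier |  |
| spring | 0.20 M | 0.20 M | 0.20 M | 3.1 mM | run made earlier |  |
| flask | 0.10 M | 0.10 M | 0.200 M | 3.1 mM |  | 12 h |

| run | time / h | left-handed substrate / % | right-handed substrate / % | left-handed product / % |
|---|---|---|---|---|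
| winter | 2.00 | 48.0 | 44.1 | 2.5 |
| winter | 4.00 | 47.3 | 43.0 | 1.4 |
| winter | 5.00 | 48.8 | 43.4 | 1.9 |
| winter | 8.00 | 48.1 | 43.4 | 1.8 |
| midnight | 0.500 | 48.1 | 43.9 | 1.5 |
| midnight | 1.33 | 47.5 | 39.4 | 3.0 |
| midnight | 3.00 | 44.3 | 38.9 | 3.8 |
| midnight | 8.00 | 46.1 | 38.0 | 4.3 |
| spring | 2.00 | 47.9 | 44.4 | 1.1 |
| spring | 4.00 | 48.5 | 43.5 | 2.1 |
| spring | 5.00 | 47.9 | 44.3 | 2.8 |
| spring | 8.00 | 47.4 | 43.6 | 1.7 |

(standard deviation of a reading: 0.5 percentage points)

- free catalyst is single-handed; left-handed substrate and right-handed substrate are mirror images of each other, charged as a racemate, each of them at the stated concentration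
- an excess is below zero if the other one leads

1. part of the left-handed substrate and right-handed substrate charged together that has reacted at 12 h
2. excess of left-handed product over right-handed product in the product at 12 h
3. excess of right-handed substrate over left-handed substrate among what is left of the two at 12 h

If the rate is k[free catalyst][partner] and both concentrations fall exponentially, the integral is closed: k times both charges, over the sum of the two decay constants. The amount reacted then follows

amount reacted = G × [free catalyst] × [partner], both as charged.

The winter run reacts 16.9 mM, so G = 40.4 M⁻¹. The midnight run, over its last three readings, reacts 30.5 mM, so G = 32.5 M⁻¹. These readings differ, so I take a rough mean, 36.4 M⁻¹, as the reach G, the molar amount reacted per charged [free catalyst] and charged [partner]. The runs never varied [partner], so that factor is my supposition.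

The spring run looks nearly the same as the flask, with equal catalyst and partner charges, but its substrate charge is doubled. It reacts 32.5 mM, which is just 8.12% of its charge. Its G reads higher, 52.4 M⁻¹, so I use the mean from the two runs with the flask's substrate charge. For the flask I reckon 22.6 mM, or 11.3%.

The forecast holds that “the catalyst dies or shuts down” and gives c = 11%, eP = −51% and eS = −6.3%.

The flask gives c = 11.6%, eP = −47.8% and eS = −6.27%, so the forecast stands.

    free catalyst + left-handed substrate ⇌ catalyst intermediate A (K = 3.20 M⁻¹, k = 1.84 M⁻¹ s⁻¹)
    free catalyst + right-handed substrate ⇌ catalyst intermediate B (K = 29.0 M⁻¹, k = 0.843 M⁻¹ s⁻¹)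
    partner + catalyst intermediate A → free catalyst + left-handed product (k = 0.0494 M⁻¹ s⁻¹)
    partner + catalyst intermediate B → free catalyst + right-handed product (k = 0.0177 M⁻¹ s⁻¹)
    2 free catalyst ⇌ resting dimer, settled at all times (K = 650 M⁻¹)
    free catalyst → spent catalyst (k = 6.17 × 10⁻⁴ s⁻¹)
    partner → decomposed reagent (k = 1.84 × 10⁻⁴ s⁻¹)

The flask's own result gives G = 37.4 M⁻¹. The main reason for the sign of eP is the reverse step, catalyst intermediate A back to free catalyst and left-handed substrate: the simulated run without that step gives eP = 92.2%, against −47.8% with it. So that run, in which left-handed product leads, is what it takes for the forecast's −51% to be wrong.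

With 0.080 M of partner, G gives 9.03 mM, or 4.52%. The computed neighbour flask reaches 4.85%.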